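One run cannot show you how the height of the D curve moves with the charge of J, for it holds its charge at one value. You have two runs, and a flask with a larger charge to foretell.

| setting | zeta | eta | flask |
|---|---|---|---|
| J | 8.5 mM | 13 mM | 17 mM |
| G | 2.9 mM (held) | 2.9 mM (held) | 2.9 mM (held) |
| remark | run made earlier | run made earlier |  |
| time |  |  | 1.0 h |

| run | time / min | D / % |
|---|---|---|
| zeta | 2.50 | 5.5 |
| zeta | 4.00 | 8.6 |
| zeta | 8.00 | 13.6 |
| zeta | 15.0 | 13.1 |
| zeta | 25.0 | 7.7 |
| zeta | 50.0 | 0.9 |
| eta | 2.50 | 6.0 |
| eta | 4.00 | 8.3 |
| eta | 8.00 | 12.1 |
| eta | 15.0 | 11.1 |
| eta | 25.0 | 6.1 |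
| eta | 50.0 | 1.2 |

(readings scatter by 0.5 percentage points)

- at the start none of G is in solution

- the moment within 1.0 h at which there is most D
- the amount of D, in percent of the J charged, at that time
- the first time at which D reaches 7.4%, in the same percent

The bench rule of thumb is to lay the percent curves over one another. If every step is first order in J or in D, with G held as it is here, the percent of D at a given time does not depend on the charge, so the ratio between two runs is one, and that is the zero of the scale. At 8.00 min, the highest reading in both runs, eta over zeta is 0.890, so the rule is strained already.

My own reckoning supposes that a pseudo-first-order route to D competes with a loss second order in J, which makes the height go as c×/(c× + cJ). The two readings give 27.8 mM for c×, the charge of J at which the two routes run level. This is rough, since the readings differ by 1.5 percentage points with a scatter of 0.5 points on each. The rule of thumb stops working as cJ/c× approaches one, and the flask stands at 0.612. Scaling zeta's height by this form, I get 11.0% for the flask.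

The forecast gives 11% at 0.16 h and the level reached at 0.06 h, holding that “some loss process is higher order in J or D”.

The flask gives 10.5% at 0.156 h and reaches the level at 0.0656 h.

    G ⇌ E, rate k1*(csat - [E]) (kL = 0.0129 s⁻¹)
    2 J → X (k = 0.0810 M⁻¹ s⁻¹)
    J + E → D (k = 0.337 M⁻¹ s⁻¹)
    E + D → Z (k = 0.954 M⁻¹ s⁻¹)

The forecast's 11% was made for the 17 mM flask and does not carry over to a neighbour flask charged with 42 mM of J, whose best is 6.36%, while c× reckons 7.07% there. In the 17 mM flask at 0.194 h, just past the peak, E turns with J into D at 0.84 of the rate at which it turns with D into Z. At 1.00 h that flask holds Z at 37.7% and D at 0.577%.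

The runs are simulated from invented constants, noise included.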